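## Retrosynthetic overview

1. Plastochromanol-8 comes from its aryl silyl ether. The C2 methyl is a decarbonylated C2–CH2–CHO arm, and the C4 methylene is a hydrogenolysed benzylic C4–O bond.
2. Both handles are stored in one bridged lactol: a chroman whose C4 oxygen and C2–CH2 arm are tied as C4–O–CH(OH)–CH2–C2.
3. Key disconnection, C3–C4: an amine-catalysed vinylogous aldol addition of the 3-methyl carbon of all-E-solanesal (as its dienamine) to a salicylaldehyde. Oxa-Michael addition of the phenol then closes the pyran ring and sets C2.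
4. Fragments: the salicylaldehyde from 2,3-dimethylhydroquinone (mono-silylation, ortho-formylation), and solanesal from solanesol, which supplies C2, C3, the C2 methyl and the whole all-E side chain.
5. Ring order: the benzene ring is bought; the pyran ring and the temporary lactol ring form together in the key step; the lactol ring is opened later.

## Conventions and assumption

R = (3E,7E,11E,15E,19E,23E,27E)-4,8,12,16,20,24,28,32-octamethyltritriaconta-3,7,11,15,19,23,27,31-octaen-1-yl, the all-E C41 chain on C2 of the target. Chroman numbering is used throughout (O1, C2, C3, C4, C4a … C8a).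

Assumption: the (R)-diarylprolinol silyl ether is taken to give the 2R series in step 4. This sense of induction is not derived here; if chiral HPLC of 14 shows the 2S series, the (S)-catalyst is used with nothing else changed.

## Route

Step 1
Reactants: 1 2,3-dimethylhydroquinone
Product: 2 2,3-dimethyl-4-(triisopropylsilyloxy)phenol
Conditions: 1 (3 equiv), TIPSCl (1 equiv), imidazole, DMF, 0 °C to rt; excess 1 recovered by base extraction
Reagents that add atoms: triisopropylsilyl chloride, CC(C)[Si](Cl)(C(C)C)C(C)C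
Why: Silyl ether formation on a symmetric diol, where either hydroxyl gives the same product and the excess of diol suppresses bis-silylation.

Step 2
Reactants: 2 2,3-dimethyl-4-(triisopropylsilyloxy)phenol
Product: 4 2-hydroxy-3,4-dimethyl-5-(triisopropylsilyloxy)benzaldehyde, via ortho-hydroxymethyl phenol 3 (not isolated)
Conditions: MgCl2, Et3N, paraformaldehyde, THF, reflux; dilute HCl work-up
Reagents that add atoms: formaldehyde (charged as paraformaldehyde), C=O
Why: Casiraghi–Skattebøl ortho-formylation, in which the magnesium phenoxide delivers formaldehyde to the only free ortho position and a second formaldehyde oxidises the benzylic alcohol 3 by hydride transfer.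

Step 3
Reactants: 5 all-E-solanesol
Product: 6 all-E-solanesal
Conditions: activated MnO2 (15 equiv), hexane/CH2Cl2, rt
Reagents that add atoms: none
Why: MnO2 oxidation is selective for the allylic alcohol and leaves the eight isolated trisubstituted alkenes and the 2E geometry untouched.

Step 4
Reactants: 4 2-hydroxy-3,4-dimethyl-5-(triisopropylsilyloxy)benzaldehyde and 6 all-E-solanesal (1.3 equiv)
Product: 9 bridged chroman lactol (2R,4R; both anomers), via vinylogous aldol adduct 7 (not isolated), via open hydroxy aldehyde 8 (not isolated)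
Conditions: (R)-2-{bis[3,5-bis(trifluoromethyl)phenyl](triethylsilyloxy)methyl}pyrrolidine (30 mol %), PhCO2H (30 mol %), toluene, rt, 4–6 d
Reagents that add atoms: none
Why: Organocatalytic domino vinylogous aldol/oxa-Michael/hemiacetalisation, in which the terminal carbon of the solanesal dienamine adds to the aldehyde of 4 (C3–C4 bond), the phenol adds to the β-carbon of the resulting iminium ion (sets C2 as R), and only the adduct with C4–OH cis to the CH2CHO arm can close to the lactol, which pulls the equilibria to 9.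

Step 5
Reactants: 9 bridged chroman lactol
Product: 10 bridged chroman lactone (2R,4R)
Conditions: Pr4N[RuO4] (5 mol %), N-methylmorpholine N-oxide, 4 Å molecular sieves, CH2Cl2, rt
Reagents that add atoms: none
Why: Ley–Griffith oxidation of a lactol to a lactone under neutral conditions that leave isolated alkenes and the aryl silyl ether alone and avoid base-induced retro-oxa-Michael opening.

Step 6
Reactants: 10 bridged chroman lactone
Product: 11 [(2R)-7,8-dimethyl-2-R-6-(triisopropylsilyloxy)chroman-2-yl]acetic acid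
Conditions: Li (8 equiv), NH3(l)/THF 2:1, −78 °C, 10 min, substrate added to the blue solution; solid NH4Cl; then 1 M HCl to pH 3
Reagents that add atoms: none
Why: Dissolving-metal (Birch-type) hydrogenolysis cleaves the benzylic C4–O bond of the ester to give C4H2 and the carboxylate, while non-conjugated alkenes are inert, the ring is not reduced without an added alcohol, and C2 is not involved.

Step 7
Reactants: 11 chroman-2-ylacetic acid
Product: 12 2-[(2R)-7,8-dimethyl-2-R-6-(triisopropylsilyloxy)chroman-2-yl]ethanol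
Conditions: LiAlH4, THF, 0 °C to rt; Fieser work-up
Reagents that add atoms: none
Why: Hydride reduction of a carboxylic acid to the primary alcohol, chosen over borane because borane would hydroborate the chain.

Step 8
Reactants: 12 chroman-2-ylethanol
Product: 13 [(2R)-7,8-dimethyl-2-R-6-(triisopropylsilyloxy)chroman-2-yl]acetaldehyde
Conditions: Dess–Martin periodinane, pyridine, CH2Cl2, 0 °C to rt
Reagents that add atoms: none
Why: Dess–Martin oxidation stops at the aldehyde under buffered, non-basic conditions, so the β-aryloxy aldehyde cannot undergo retro-oxa-Michael opening.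

Step 9
Reactants: 13 chroman-2-ylacetaldehyde
Product: 14 plastochromanol-8 triisopropylsilyl ether
Conditions: RhCl(PPh3)3 (1.2 equiv), degassed toluene, 110 °C
Reagents that add atoms: none
Why: Tsuji–Wilkinson decarbonylation (formyl C–H insertion, CO extrusion, C–H reductive elimination) turns CH2CHO into CH3 without radicals; the alkyl–rhodium intermediate has no β-hydrogen and the trisubstituted alkenes do not react.

Step 10
Reactants: 14 plastochromanol-8 triisopropylsilyl ether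
Product: 15 plastochromanol-8
Conditions: Bu4NF, AcOH (1:1), THF, 0 °C, argon
Reagents that add atoms: none
Why: Fluoride cleaves the aryl Si–O bond, and the acetic acid buffer keeps the air-sensitive chromanol from sitting as its phenoxide.

## Compound list

1 | 2,3-dimethylbenzene-1,4-diol (2,3-dimethylhydroquinone) | Cc1c(O)ccc(O)c1C | starting material
2 | 2,3-dimethyl-4-(triisopropylsilyloxy)phenol | Cc1c(O)ccc(O[Si](C(C)C)(C(C)C)C(C)C)c1C | intermediate
3 | 6-(hydroxymethyl)-2,3-dimethyl-4-(triisopropylsilyloxy)phenol (present as magnesium phenoxide, not isolated) | OCc1cc(O[Si](C(C)C)(C(C)C)C(C)C)c(C)c(C)c1O | intermediate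
4 | 2-hydroxy-3,4-dimethyl-5-(triisopropylsilyloxy)benzaldehyde | O=Cc1cc(O[Si](C(C)C)(C(C)C)C(C)C)c(C)c(C)c1O | intermediate
5 | all-E-solanesol, (2E,6E,10E,14E,18E,22E,26E,30E)-3,7,11,15,19,23,27,31,35-nonamethylhexatriaconta-2,6,10,14,18,22,26,30,34-nonaen-1-ol | CC(C)=CCC/C(C)=C/CC/C(C)=C/CC/C(C)=C/CC/C(C)=C/CC/C(C)=C/CC/C(C)=C/CC/C(C)=C/CC/C(C)=C/CO | starting material
6 | all-E-solanesal (the corresponding 2-enal) | CC(C)=CCC/C(C)=C/CC/C(C)=C/CC/C(C)=C/CC/C(C)=C/CC/C(C)=C/CC/C(C)=C/CC/C(C)=C/CC/C(C)=C/C=O | intermediate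
7 | vinylogous aldol adduct: enal OHC–CH=C(R)–CH2–CH(OH)Ar with an (R)-configured benzylic carbinol, Ar = 2-hydroxy-3,4-dimethyl-5-(triisopropylsilyloxy)phenyl; held on the catalyst as iminium ion, enal geometry not defined, not isolated | CC(C)=CCC/C(C)=C/CC/C(C)=C/CC/C(C)=C/CC/C(C)=C/CC/C(C)=C/CC/C(C)=C/CC/C(C)=C/CCC(=CC=O)C[C@@H](O)c1cc(O[Si](C(C)C)(C(C)C)C(C)C)c(C)c(C)c1O | intermediate
8 | [(2R,4R)-4-hydroxy-7,8-dimethyl-2-R-6-(triisopropylsilyloxy)chroman-2-yl]acetaldehyde (open form of 9, not isolated) | CC(C)=CCC/C(C)=C/CC/C(C)=C/CC/C(C)=C/CC/C(C)=C/CC/C(C)=C/CC/C(C)=C/CC/C(C)=C/CC[C@]1(CC=O)C[C@@H](O)c2cc(O[Si](C(C)C)(C(C)C)C(C)C)c(C)c(C)c2O1 | intermediate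
9 | bridged lactol: (2R,4R)-7,8-dimethyl-2-R-6-(triisopropylsilyloxy)chroman with C4–O–CH(OH)–CH2–C2 bridge, both anomers | CC(C)=CCC/C(C)=C/CC/C(C)=C/CC/C(C)=C/CC/C(C)=C/CC/C(C)=C/CC/C(C)=C/CC/C(C)=C/CC[C@]12CC(O)O[C@H](C1)c1cc(O[Si](C(C)C)(C(C)C)C(C)C)c(C)c(C)c1O2 | intermediate
10 | bridged lactone: as 9 with C4–O–C(=O)–CH2–C2 bridge, (2R,4R) | CC(C)=CCC/C(C)=C/CC/C(C)=C/CC/C(C)=C/CC/C(C)=C/CC/C(C)=C/CC/C(C)=C/CC/C(C)=C/CC[C@]12CC(=O)O[C@H](C1)c1cc(O[Si](C(C)C)(C(C)C)C(C)C)c(C)c(C)c1O2 | intermediate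
11 | [(2R)-7,8-dimethyl-2-R-6-(triisopropylsilyloxy)chroman-2-yl]acetic acid | CC(C)=CCC/C(C)=C/CC/C(C)=C/CC/C(C)=C/CC/C(C)=C/CC/C(C)=C/CC/C(C)=C/CC/C(C)=C/CC[C@]1(CC(=O)O)CCc2cc(O[Si](C(C)C)(C(C)C)C(C)C)c(C)c(C)c2O1 | intermediate
12 | 2-[(2R)-7,8-dimethyl-2-R-6-(triisopropylsilyloxy)chroman-2-yl]ethanol | CC(C)=CCC/C(C)=C/CC/C(C)=C/CC/C(C)=C/CC/C(C)=C/CC/C(C)=C/CC/C(C)=C/CC/C(C)=C/CC[C@]1(CCO)CCc2cc(O[Si](C(C)C)(C(C)C)C(C)C)c(C)c(C)c2O1 | intermediate
13 | [(2R)-7,8-dimethyl-2-R-6-(triisopropylsilyloxy)chroman-2-yl]acetaldehyde | CC(C)=CCC/C(C)=C/CC/C(C)=C/CC/C(C)=C/CC/C(C)=C/CC/C(C)=C/CC/C(C)=C/CC/C(C)=C/CC[C@]1(CC=O)CCc2cc(O[Si](C(C)C)(C(C)C)C(C)C)c(C)c(C)c2O1 | intermediate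
14 | (2R)-2,7,8-trimethyl-2-R-6-(triisopropylsilyloxy)chroman (plastochromanol-8 triisopropylsilyl ether) | CC(C)=CCC/C(C)=C/CC/C(C)=C/CC/C(C)=C/CC/C(C)=C/CC/C(C)=C/CC/C(C)=C/CC/C(C)=C/CC[C@]1(C)CCc2cc(O[Si](C(C)C)(C(C)C)C(C)C)c(C)c(C)c2O1 | intermediate
15 | plastochromanol-8, (2R)-2,7,8-trimethyl-2-R-chroman-6-ol | CC(C)=CCC/C(C)=C/CC/C(C)=C/CC/C(C)=C/CC/C(C)=C/CC/C(C)=C/CC/C(C)=C/CC/C(C)=C/CC[C@]1(C)CCc2cc(O)c(C)c(C)c2O1 | target

## Count and risk

Total step count: 10. Longest linear sequence: 9 steps (steps 1, 2, 4, 5, 6, 7, 8, 9, 10 from 2,3-dimethylhydroquinone).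

Steps most likely to fail:

**Step 4 (domino aldol/oxa-Michael with a C45 enal).** Conversion, the sense and level of induction, and competing dienamine formation at C4 of solanesal are all uncertain. The fallback sets the stereocentre by reagent control and closes the pyran ring by C–O coupling. It sets out from solanesol 5 and phenol 2 and comes back at silyl ether 14.
- Sharpless epoxidation of 5 (Ti(OiPr)4, D-(−)-diethyl tartrate, t-BuOOH, 4 Å molecular sieves, CH2Cl2, −20 °C) gives (2R,3R)-2,3-epoxysolanesol F1.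
- Iodine, PPh3 and imidazole give the epoxy iodide F2.
- Zn dust in EtOH/AcOH at reflux opens F2 reductively to the (R)-tertiary vinyl carbinol F3. The C–O bond of the stereocentre is never broken.
- Phenol 2 is iodinated ortho to the hydroxyl (N-iodosuccinimide, MeCN) to give 6-iodo-2,3-dimethyl-4-(triisopropylsilyloxy)phenol F4.
- 9-BBN hydroborates only the vinyl group of F3 to give the alkylborane F5.
- F5 is coupled in the same flask with F4 (Pd(dppf)Cl2, K3PO4, DMF/THF/H2O, 50 °C) to give the phenol–tertiary alcohol F6.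
- PhNTf2 and K2CO3 convert the phenol into the aryl triflate F7.
- Intramolecular etherification (Pd(OAc)2, 2-(di-tert-butylphosphino)-1,1'-binaphthyl, Cs2CO3, toluene, 80 °C) bonds the tertiary oxygen to the ring with retention at C2 and gives 14.

**Step 6 (Li/NH3 cleavage of the benzylic lactone).** Lithium amide could enolise the lactone and open the pyran ring by retro-oxa-Michael reaction, and the silyl ether or the arene could be attacked. The fallback removes the C4 oxygen through a ketone instead. It sets out from lactone 10 and comes back at alcohol 12.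
- LiAlH4 (THF, 0 °C) gives the (4R)-4-hydroxychroman-2-ylethanol diol F8.
- MnO2 (CH2Cl2) oxidises only the benzylic alcohol to the 4-chromanone F9.
- TsNHNH2 (EtOH, 50 °C) gives the tosylhydrazone F10.
- Catecholborane (CHCl3, 0 °C) and then NaOAc·3H2O at reflux reduce C4 to CH2 and give 12.

**Step 9 (rhodium decarbonylation of a hindered β-aryloxy aldehyde).** The reaction may be slow at the neopentyl-type position, and prolonged heating could open the pyran ring. The fallback removes the carbon as CO2 by a radical route. It sets out from acid 11 and comes back at 14, bypassing steps 7 and 8.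
- Dicyclohexylcarbodiimide, N-hydroxypyridine-2-thione and catalytic 4-dimethylaminopyridine (CH2Cl2, dark) give the Barton ester F11.
- Visible-light photolysis in benzene with a large excess of PhSH gives 14. PhSH is used as a fast hydrogen donor so that reduction of the primary radical outruns its 5-exo cyclisation onto the first chain alkene.

## Further compounds

F1 | step 4 | (2R,3R)-2,3-epoxysolanesol | CC(C)=CCC/C(C)=C/CC/C(C)=C/CC/C(C)=C/CC/C(C)=C/CC/C(C)=C/CC/C(C)=C/CC/C(C)=C/CC[C@@]1(C)O[C@@H]1CO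
F2 | step 4 | 1-iodo-2,3-epoxide of solanesol, same spatial arrangement as F1 (descriptors 2S,3R) | CC(C)=CCC/C(C)=C/CC/C(C)=C/CC/C(C)=C/CC/C(C)=C/CC/C(C)=C/CC/C(C)=C/CC/C(C)=C/CC[C@@]1(C)O[C@@H]1CI
F3 | step 4 | (3R,6E,10E,14E,18E,22E,26E,30E)-3,7,11,15,19,23,27,31,35-nonamethylhexatriaconta-1,6,10,14,18,22,26,30,34-nonaen-3-ol | CC(C)=CCC/C(C)=C/CC/C(C)=C/CC/C(C)=C/CC/C(C)=C/CC/C(C)=C/CC/C(C)=C/CC/C(C)=C/CC[C@@](C)(O)C=C
F4 | step 4 | 6-iodo-2,3-dimethyl-4-(triisopropylsilyloxy)phenol | Ic1cc(O[Si](C(C)C)(C(C)C)C(C)C)c(C)c(C)c1O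
F5 | step 4 | B-alkyl-9-borabicyclo[3.3.1]nonane from hydroboration of the vinyl group of F3, carbinol centre unchanged | CC(C)=CCC/C(C)=C/CC/C(C)=C/CC/C(C)=C/CC/C(C)=C/CC/C(C)=C/CC/C(C)=C/CC/C(C)=C/CC[C@@](C)(O)CCB1C2CCCC1CCC2
F6 | step 4 | 6-[(3R)-3-hydroxy-3-methyl-alkyl]-2,3-dimethyl-4-(triisopropylsilyloxy)phenol, the alkyl chain being that of F3 with the vinyl group saturated | CC(C)=CCC/C(C)=C/CC/C(C)=C/CC/C(C)=C/CC/C(C)=C/CC/C(C)=C/CC/C(C)=C/CC/C(C)=C/CC[C@@](C)(O)CCc1cc(O[Si](C(C)C)(C(C)C)C(C)C)c(C)c(C)c1O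
F7 | step 4 | aryl trifluoromethanesulfonate of F6 | CC(C)=CCC/C(C)=C/CC/C(C)=C/CC/C(C)=C/CC/C(C)=C/CC/C(C)=C/CC/C(C)=C/CC/C(C)=C/CC[C@@](C)(O)CCc1cc(O[Si](C(C)C)(C(C)C)C(C)C)c(C)c(C)c1OS(=O)(=O)C(F)(F)F
F8 | step 6 | 2-[(4R)-4-hydroxy-7,8-dimethyl-2-R-6-(triisopropylsilyloxy)chroman-2-yl]ethanol, C2 arranged as in 10 (descriptor 2S) | CC(C)=CCC/C(C)=C/CC/C(C)=C/CC/C(C)=C/CC/C(C)=C/CC/C(C)=C/CC/C(C)=C/CC/C(C)=C/CC[C@]1(CCO)C[C@@H](O)c2cc(O[Si](C(C)C)(C(C)C)C(C)C)c(C)c(C)c2O1
F9 | step 6 | 2-(2-hydroxyethyl)-7,8-dimethyl-2-R-6-(triisopropylsilyloxy)chroman-4-one, C2 arranged as in 10 | CC(C)=CCC/C(C)=C/CC/C(C)=C/CC/C(C)=C/CC/C(C)=C/CC/C(C)=C/CC/C(C)=C/CC/C(C)=C/CC[C@]1(CCO)CC(=O)c2cc(O[Si](C(C)C)(C(C)C)C(C)C)c(C)c(C)c2O1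
F10 | step 6 | p-toluenesulfonylhydrazone of F9 | CC(C)=CCC/C(C)=C/CC/C(C)=C/CC/C(C)=C/CC/C(C)=C/CC/C(C)=C/CC/C(C)=C/CC/C(C)=C/CC[C@]1(CCO)CC(=NNS(=O)(=O)c3ccc(C)cc3)c2cc(O[Si](C(C)C)(C(C)C)C(C)C)c(C)c(C)c2O1
F11 | step 9 | 2-thioxopyridin-1(2H)-yl ester (Barton ester) of acid 11 | CC(C)=CCC/C(C)=C/CC/C(C)=C/CC/C(C)=C/CC/C(C)=C/CC/C(C)=C/CC/C(C)=C/CC/C(C)=C/CC[C@]1(CC(=O)ON3C=CC=CC3=S)CCc2cc(O[Si](C(C)C)(C(C)C)C(C)C)c(C)c(C)c2O1
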